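If each turn of substrate into target runs through the catalyst, two flasks charged alike in substrate and capture agent should share one clock: the catalyst dose, [free catalyst] as charged times the time elapsed.

common to all: substrate 20 mM
- ash: capture agent 2 mM; free catalyst 3 mM; the very flask that is asked about, followed so far
- maple: capture agent 2 mM; free catalyst 4.5 mM; run made earlier
- flask: capture agent 2.00 mM; free catalyst 3.0 mM; time 1.0 h

| run | time / min | target / % | substrate / % |
|---|---|---|---|
| ash | 8.00 | 21.2 | 70.3 |
| ash | 10.0 | 22.5 | 68.5 |
| ash | 12.0 | 24.0 | 63.2 |
| maple | 8.00 | 24.7 | 60.9 |
| maple | 10.0 | 27.7 | 57.2 |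
| maple | 12.0 | 30.2 | 54.1 |
| maple | 15.0 | 31.3 | 50.4 |
| maple | 20.0 | 33.2 | 44.5 |
| maple | 25.0 | 32.8 | 43.0 |

(readings scatter by 1 percentage point)

- when, up to 1.0 h, the flask holds most target
- the amount of target, in percent of the substrate charged, at that time



I read the pace of the flask as a ladder, fastest rung first. Before the first reading something quick has happened: at 8.00 min the ash run has lost 29.7% of its substrate but shows 21.2% target. So the following amount is missing from both columns:

missing = 1.70 mM

That is less than the 3 mM of catalyst charged, and I take it to be sitting on the catalyst.

On the next rung target climbs, and here I can test the clock. Ash at 12.0 min and maple at 8.00 min have the same dose, 36.0 mM·min. They read 24.0% and 24.7% target, and 63.2% and 60.9% substrate, which is close for readings good to 1 percentage point.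

The top rung is the peak. Maple reads 33.2% at 20.0 min and 32.8% at 25.0 min, a difference inside the scatter, so I put its top midway at 22.5 min. That gives the peak dose, the dose at which target stops gaining:

peak dose = 4.5 mM × 22.5 min = 101 mM·min

time in the flask = 101 mM·min / 3.0 mM = 0.563 h

I expect about 33.2% there, and a fall afterwards, since the dose at 1.0 h is 180 mM·min, well past the peak dose.

The forecast differs from my reckoning, giving 29% at 1 h, later and lower, on the ground that “The catalyst seems to be dying”.

The flask gives 34.3% at 0.527 h.

    free catalyst + target → free catalyst + over-reaction product (k = 10.3 L mol⁻¹ min⁻¹)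
    catalyst intermediate ⇌ free catalyst + target (K = 0.00958 M, k = 0.421 min⁻¹)
    catalyst intermediate + capture agent → trapped intermediate (k = 3.32 L mol⁻¹ min⁻¹)
    substrate + free catalyst ⇌ catalyst intermediate (K = 104 L mol⁻¹, k = 92.9 L mol⁻¹ min⁻¹)
    free catalyst → spent catalyst (k = 2.80 × 10⁻⁵ min⁻¹)

That top stands at a dose of 94.9 mM·min, close to my 101 mM·min. A neighbour flask, the same charge stopped at 15 min, has a dose of 45.0 mM·min, equal to maple at 10.0 min, and holds 28.9% target against maple's reading of 27.7%. The largest single effect on the height of the top that a run shows is that of the way back from catalyst intermediate to substrate + free catalyst: the same flask without that way back reaches 68.3% instead of 34.3%.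

The data were computed from invented constants; scatter was added.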